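**Retrosynthetic overview**

1. The isopropenyl group comes from dehydration of a C7 tertiary carbinol (acetone aldol); the C9 angelate and C3 senecioate come from acylation of a 9β-hydroxy and a 3α-hydroxy group; C9–O comes from Rubottom oxidation and C10–H from cis-hydrogenation of an octalone.
2. Ring A (C1–C2–C3–C4–C5–C10) is not annulated. It is grown from the cyclopentanone ring of (S)-Hajos–Parrish ketone by a semipinacol 1,2-shift that inserts the CH–CH3 carbon (C4) between the carbonyl carbon (future C3) and the angular quaternary carbon (future C5).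
3. Enabling feature: a tertiary carbinol carbon inside the five-membered ring, bonded to the methyl-bearing quaternary ring-fusion carbon and carrying an exocyclic (R)-CH(OMs)CH3 group. The ring C–C bond antiperiplanar to the mesylate migrates, which creates the cis-vicinal C4/C5 methyl pair and the C3 carbonyl in one event.
4. Ring order: ring B with the C5 stereocentre is bought in the Hajos–Parrish ketone; ring A is enlarged from five to six atoms; then the C3 and ring B functionality is set by thermodynamic or convex-face control in the cis-decalin.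

Key step: step 5

Remark (numbering): compounds 1–7 are numbered as indenes (C1 = cyclopentanone carbon, C7a = methyl-bearing ring-fusion carbon, C5 = six-ring carbonyl carbon). Compounds 8–26 carry eremophilane numbers (C3 oxygenated, C4 = CH–CH3, C5 = quaternary C–CH3, C7 side-chain carbon, C8 ketone, C9 oxygenated, C10 ring-fusion CH). β is the face of the angular methyl group.

Remark (target): the target is read as (3R,4R,5R,7R,9R,10S), i.e. 3α-senecioyloxy, 4β-CH3, 5β-CH3, 7β-isopropenyl, 9β-angeloyloxy, 10β-H (cis-decalin). In the chair–chair form with the C5 methyl axial on ring A, all other ring substituents are equatorial.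

Assumption: (S)-Hajos–Parrish ketone is taken as purchased.

**Route**

Step 1
Reactants: 1 (S)-Hajos–Parrish ketone
Product: 2 enone dithiolane of 1
Conditions: HSCH2CH2SH (1.05 equiv), BF3·OEt2 (0.2 equiv), MeOH, 0 °C → rt
Reagents that add atoms: ethane-1,2-dithiol (SCCS)
Why: Acid-catalysed thioketalisation is selective for the conjugated six-ring carbonyl over the neopentyl cyclopentanone (as for steroidal 4-en-3-ones beside a 17-ketone) and leaves the C3a=C4 double bond in place, so the C1 ketone remains as the only carbonyl group; no stereocentre is formed.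

Step 2
Reactants: 2 enone dithiolane
Product: 4 1α-acetyl-1β-hydroxy dithiolane (ketol), via lithium alkoxide of the 1-ethoxyvinyl adduct 3 (not isolated)
Conditions: ethyl vinyl ether, t-BuLi, THF, −78 → 0 °C; then 2, −78 °C; then 1 M HCl, THF, 0 °C
Reagents that add atoms: ethyl vinyl ether (C=COCC); water (O)
Why: 1,2-Addition of the acetyl-anion equivalent 1-ethoxyvinyllithium to the C1 ketone occurs from the α-face, anti to the axial C7a methyl group (as in hydride and organometallic additions to Hajos–Parrish and 17-keto steroid ketones), which sets the tertiary carbinol with OH β, and mild acid hydrolysis of the enol ether unmasks the methyl ketone without touching the dithiolane.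

Step 3
Reactants: 4 ketol
Product: 5 1β-hydroxy-1α-[(1R)-1-hydroxyethyl] dithiolane (diol)
Conditions: Zn(BH4)2, Et2O, −20 °C
Reagents that add atoms: none
Why: Chelation-controlled (Cram chelate) reduction: zinc bridges the hydroxyl and carbonyl oxygens and hydride is delivered to the side of the chelate that faces the ring CH2 (C2) and not the quaternary C7a, which gives the (R)-carbinol.

Step 4
Reactants: 5 diol
Product: 6 secondary mesylate of 5
Conditions: MsCl (1.2 equiv), Et3N, CH2Cl2, −20 °C
Reagents that add atoms: methanesulfonyl chloride (CS(=O)(=O)Cl)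
Why: Sulfonylation with MsCl/Et3N at low temperature takes the secondary hydroxyl only, since the tertiary hydroxyl is too hindered, and retains the carbinol configuration.

Step 5
Reactants: 6 α-hydroxy mesylate
Product: 8 4β,5β-dimethyl-Δ9(10)-octalin-3,8-dione 8-dithiolane, via diethylaluminium alkoxide 7 (not isolated)
Conditions: Et3Al (3 equiv), CH2Cl2, −78 → −20 °C; aq. NH4Cl
Reagents that add atoms: none
Why: Et3Al turns the tertiary hydroxyl into an O–AlEt2 alkoxide and binds the mesylate oxygen, and the C1–C7a bond, antiperiplanar to the C–OMs bond, migrates in a concerted pinacol-type (semipinacol) 1,2-shift while C1 becomes the ketone carbon. The closest known reaction types are the organoaluminium-promoted rearrangement of α-hydroxy mesylates (Tsuchihashi–Suzuki) and the D-homoannulation of 17-hydroxy-20-sulfonyloxy steroids. No ring is closed: the cyclopentane ring C1–C2–C3–C3a–C7a is enlarged to six-membered ring A by insertion of the CH(CH3) carbon between C1 and C7a through a bridged three-centre transition state, so the mode is a 1,2-alkyl shift with ring expansion by one atom. The new stereocentre C4 is fixed by the substrate, because the shift is stereospecific with inversion at the (R)-configured mesylate carbon and retention at the migrating quaternary carbon, which gives the cis 4β,5β-dimethyl pair. The step needs migration of the quaternary carbon C7a instead of the ring CH2 (C2) and instead of epoxide closure; this should be secured by the higher migratory aptitude of the fully substituted carbon, by the rotamer in which the bulky aluminium-bound mesylate lies anti to C7a while the side-chain methyl sits on the α-side away from the β-axial angular methyl, and by the low nucleophilicity of the aluminium-bound oxygen.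

Step 6
Reactants: 8 ring-enlarged dithiolane ketone
Product: 9 4β,5β-dimethyl-Δ9(10)-octalin-3,8-dione
Conditions: HgCl2, CaCO3, MeCN/H2O (4:1), rt
Reagents that add atoms: water (O)
Why: HgCl2-assisted hydrolysis of the dithiolane (thiophilic metal activation) regenerates the conjugated enone under CaCO3 buffering, so that the C4 centre next to the C3 ketone is not exposed to acid or base.

Step 7
Reactants: 9 enedione
Product: 10 cis-fused 4β,5β-dimethyl-10βH-decalin-3,8-dione
Conditions: H2 (1 atm), 10% Pd/C, pyridine, rt
Reagents that add atoms: none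
Why: Heterogeneous hydrogenation of an angularly methylated octalone over Pd in pyridine delivers hydrogen to the β-face of C10 (the 5β-selectivity known for steroidal 4-en-3-ones), which gives the cis-fused decalin with 10β-H.

Step 8
Reactants: 10 cis-dione
Product: 11 8-(1,3-dioxolane) of 10
Conditions: (TMSOCH2)2 (1.1 equiv), TMSOTf (5 mol%), CH2Cl2, −78 → −30 °C; pyridine quench
Reagents that add atoms: 1,2-bis(trimethylsilyloxy)ethane (C[Si](C)(C)OCCO[Si](C)(C)C)
Why: Noyori ketalisation (aprotic, low temperature) takes the unhindered C8 ketone and not the C3 ketone, which is flanked by the C4 methine and would place a ketal oxygen 1,3-diaxial to the C5 methyl group; no epimerisable centre is touched.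

Step 9
Reactants: 11 ketal ketone
Product: 12 3α-hydroxy ketal
Conditions: Li, liq. NH3, THF, t-BuOH (2 equiv), −78 °C; NH4Cl
Reagents that add atoms: none
Why: Dissolving-metal reduction gives the thermodynamically favoured equatorial alcohol (3α-OH, trans to the C4 methyl), whereas hydride reagents would be forced to the equatorial trajectory by the syn-axial C5 methyl and give the 3β-epimer; the C8 ketal holds the cis-decalin in the conformer in which the 4β-methyl is equatorial, so C4 should not be lost under these basic conditions.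

Step 10
Reactants: 12 3α-hydroxy ketal; 13 3-methylbut-2-enoic acid
Product: 14 3α-senecioate ketal
Conditions: DCC, DMAP (0.1 equiv), CH2Cl2, 0 °C → rt
Reagents that add atoms: none
Why: Steglich esterification (DCC/DMAP) of the equatorial secondary alcohol; the mild carbodiimide activation avoids the vinylketene pathway that deconjugates senecioyl chloride.

Step 11
Reactants: 14 senecioate ketal
Product: 15 3α-senecioyloxy-4β,5β-dimethyl-10βH-decalin-8-one
Conditions: 1 M HCl, THF, rt
Reagents that add atoms: water (O)
Why: Acid-catalysed hydrolysis of the dioxolane frees the C8 ketone; the ester and the now non-epimerisable C4 centre are stable.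

Step 12
Reactants: 15 senecioate ketone
Product: 16 8-trimethylsilyloxy-Δ8(9) enol ether
Conditions: TMSCl, NaI, Et3N, MeCN, rt
Reagents that add atoms: chlorotrimethylsilane (C[Si](C)(C)Cl)
Why: Thermodynamic silyl enol ether formation with iodotrimethylsilane generated in the flask and Et3N: cis-fused 4a-methyl-2-decalones (the 5β-3-keto steroid pattern) enolise towards the ring-fusion side, i.e. towards C9.

Step 13
Reactants: 16 silyl enol ether
Product: 18 9β-hydroxy-3α-senecioyloxy ketone, via 9β-trimethylsilyloxy ketone 17 (not isolated)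
Conditions: mCPBA, NaHCO3, CH2Cl2, −20 → 0 °C; then 1 M HCl, THF, 0 °C
Reagents that add atoms: 3-chloroperbenzoic acid (OOC(=O)c1cccc(Cl)c1)
Why: Rubottom oxidation: the peracid attacks the enol ether from the convex β-face (the α-face is covered by the axial C4–C5 bond of ring A) and silyl transfer gives the α-silyloxy ketone, so that the hydroxyl is 9β, which is also the equatorial, thermodynamically preferred position.

Step 14
Reactants: 18 α-hydroxy ketone
Product: 19 9β-trimethylsilyloxy-8-trimethylsilyloxy-Δ7(8) enol ether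
Conditions: TMSOTf (2.4 equiv), Et3N (3 equiv), CH2Cl2, 0 °C; pentane, filtration
Reagents that add atoms: trimethylsilyl trifluoromethanesulfonate (C[Si](C)(C)OS(=O)(=O)C(F)(F)F)
Why: Soft enolisation with TMSOTf/Et3N silylates the 9-hydroxyl and forms the enol ether on the CH2 side (C7), away from the silyloxy-bearing methine, without a strong base that could attack the ester.

Step 15
Reactants: 19 bis-silyl enol ether
Product: 21 9β,11-dihydroxy-3α-senecioyloxy-10βH-eremophilan-8-one, via trichlorotitanium aldolate 20 (not isolated)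
Conditions: acetone (3 equiv), TiCl4 (1.2 equiv), CH2Cl2, −78 °C; then 1 M HCl, THF, 0 °C
Reagents that add atoms: acetone (CC(C)=O)
Why: Mukaiyama aldol addition to acetone under TiCl4 activation: the electrophile enters C7 from the convex β-face (the α-face is blocked by the syn-axial C4–C5 bond), which places the 2-hydroxypropan-2-yl group 7β and equatorial, and the acidic work-up removes the silyl ether.

Step 16
Reactants: 21 diol ketone; 22 angelic acid
Product: 24 9β-angeloyloxy-11-hydroxy-3α-senecioyloxy-10βH-eremophilan-8-one, via angelic 2,4,6-trichlorobenzoic anhydride 23 (not isolated)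
Conditions: 22, 2,4,6-trichlorobenzoyl chloride, Et3N, toluene, rt; then 21, toluene, 60 °C
Reagents that add atoms: none
Why: Yamaguchi esterification through the mixed 2,4,6-trichlorobenzoic anhydride acylates the secondary α-ketol hydroxyl (the tertiary hydroxyl is inert) and, run without a nucleophilic catalyst, is known to transfer the angeloyl group without Z to E isomerisation.

Step 17
Reactants: 24 tertiary alcohol diester
Product: 26 CNP0164025.2, via triethylammonium sulfamate ester 25 (not isolated)
Conditions: Burgess reagent (methyl N-(triethylammoniumsulfonyl)carbamate), toluene, 50 °C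
Reagents that add atoms: none
Why: Burgess dehydration is a thermal syn-elimination of the sulfamate ester: any of the six methyl hydrogens can reach the syn-periplanar geometry without strain, while the ring C7–H could do so only by eclipsing both methyl groups against ring bonds, so the isopropenyl group should form, and the neutral conditions spare the C7 and C9 centres and both esters.

**Compound list**

1 | (S)-Hajos–Parrish ketone, (7aS)-7a-methyl-2,3,7,7a-tetrahydro-1H-indene-1,5(6H)-dione | C1C[C@@]2(C)C(CCC2=O)=CC1=O | starting material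
2 | (7aS)-7a-methyl-2,3,7,7a-tetrahydro-1H-indene-1,5(6H)-dione 5-(ethane-1,2-diyl dithioketal) | C1C[C@@]2(C)C(CCC2=O)=CC13SCCS3 | intermediate
3 | lithium (1S,7aS)-1α-(1-ethoxyvinyl)-1β-oxido derivative of 2 | C1C[C@@]2(C)C(CC[C@@]2([O-])C(=C)OCC)=CC13SCCS3.[Li+] | intermediate
4 | (1S,7aS)-1α-acetyl-1β-hydroxy-7a-methyl-1,2,3,6,7,7a-hexahydro-5H-inden-5-one 5-(ethane-1,2-diyl dithioketal) | C1C[C@@]2(C)C(CC[C@@]2(O)C(C)=O)=CC13SCCS3 | intermediate
5 | (1S,7aS)-1β-hydroxy-1α-[(1R)-1-hydroxyethyl]-7a-methyl-1,2,3,6,7,7a-hexahydro-5H-inden-5-one 5-(ethane-1,2-diyl dithioketal) | C1C[C@@]2(C)C(CC[C@@]2(O)[C@@H](C)O)=CC13SCCS3 | intermediate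
6 | secondary methanesulfonate of 5, side chain (1R)-CH(OMs)CH3 on the α-face, tertiary OH β | C1C[C@@]2(C)C(CC[C@@]2(O)[C@@H](C)OS(C)(=O)=O)=CC13SCCS3 | intermediate
7 | diethylaluminium alkoxide of 6 | C1C[C@@]2(C)C(CC[C@@]2(O[Al](CC)CC)[C@@H](C)OS(C)(=O)=O)=CC13SCCS3 | intermediate
8 | (4R,5R)-4β,5β-dimethyl-Δ9(10)-octalin-3,8-dione 8-(ethane-1,2-diyl dithioketal) | C1C[C@@]2(C)C(CCC(=O)[C@@H]2C)=CC13SCCS3 | intermediate
9 | (4R,5R)-4β,5β-dimethyl-Δ9(10)-octalin-3,8-dione | C1C[C@@]2(C)C(CCC(=O)[C@@H]2C)=CC1=O | intermediate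
10 | cis-fused 4β,5β-dimethyl-10βH-decalin-3,8-dione | C1C[C@@]2(C)[C@H](CCC(=O)[C@@H]2C)CC1=O | intermediate
11 | 4β,5β-dimethyl-10βH-decalin-3,8-dione 8-(1,3-dioxolane) | C1C[C@@]2(C)[C@H](CCC(=O)[C@@H]2C)CC13OCCO3 | intermediate
12 | 3α-hydroxy-4β,5β-dimethyl-10βH-decalin-8-one 8-(1,3-dioxolane) | C1C[C@@]2(C)[C@H](CC[C@@H](O)[C@@H]2C)CC13OCCO3 | intermediate
13 | 3-methylbut-2-enoic acid (senecioic acid) | CC(C)=CC(=O)O | starting material
14 | 3α-(3-methylbut-2-enoyloxy)-4β,5β-dimethyl-10βH-decalin-8-one 8-(1,3-dioxolane) | C1C[C@@]2(C)[C@H](CC[C@@H](OC(=O)C=C(C)C)[C@@H]2C)CC13OCCO3 | intermediate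
15 | 3α-(3-methylbut-2-enoyloxy)-4β,5β-dimethyl-10βH-decalin-8-one | C1C[C@@]2(C)[C@H](CC[C@@H](OC(=O)C=C(C)C)[C@@H]2C)CC1=O | intermediate
16 | 8-trimethylsilyloxy-Δ8(9) enol ether of 15 | C1C[C@@]2(C)[C@H](CC[C@@H](OC(=O)C=C(C)C)[C@@H]2C)C=C1O[Si](C)(C)C | intermediate
17 | 9β-trimethylsilyloxy-3α-(3-methylbut-2-enoyloxy)-4β,5β-dimethyl-10βH-decalin-8-one | C1C[C@@]2(C)[C@H](CC[C@@H](OC(=O)C=C(C)C)[C@@H]2C)[C@@H](O[Si](C)(C)C)C1=O | intermediate
18 | 9β-hydroxy-3α-(3-methylbut-2-enoyloxy)-4β,5β-dimethyl-10βH-decalin-8-one | C1C[C@@]2(C)[C@H](CC[C@@H](OC(=O)C=C(C)C)[C@@H]2C)[C@@H](O)C1=O | intermediate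
19 | 8,9β-bis(trimethylsilyloxy)-Δ7(8) enol ether of 18 | C=1C[C@@]2(C)[C@H](CC[C@@H](OC(=O)C=C(C)C)[C@@H]2C)[C@@H](O[Si](C)(C)C)C=1O[Si](C)(C)C | intermediate
20 | trichlorotitanium alkoxide of the 7β-(2-hydroxypropan-2-yl)-9β-trimethylsilyloxy ketone | CC(C)(O[Ti](Cl)(Cl)Cl)[C@H]1C[C@@]2(C)[C@H](CC[C@@H](OC(=O)C=C(C)C)[C@@H]2C)[C@@H](O[Si](C)(C)C)C1=O | intermediate
21 | 9β,11-dihydroxy-3α-(3-methylbut-2-enoyloxy)-10βH-eremophilan-8-one (7β side chain) | CC(C)(O)[C@H]1C[C@@]2(C)[C@H](CC[C@@H](OC(=O)C=C(C)C)[C@@H]2C)[C@@H](O)C1=O | intermediate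
22 | angelic acid, (Z)-2-methylbut-2-enoic acid | C/C=C(/C)C(=O)O | starting material
23 | angelic 2,4,6-trichlorobenzoic anhydride | C/C=C(/C)C(=O)OC(=O)c1c(Cl)cc(Cl)cc1Cl | intermediate
24 | 9β-angeloyloxy-11-hydroxy-3α-(3-methylbut-2-enoyloxy)-10βH-eremophilan-8-one | CC(C)(O)[C@H]1C[C@@]2(C)[C@H](CC[C@@H](OC(=O)C=C(C)C)[C@@H]2C)[C@@H](OC(=O)/C(C)=C\C)C1=O | intermediate
25 | triethylammonium salt of the C11 N-(methoxycarbonyl)sulfamate ester of 24 | CC(C)(OS(=O)(=O)[N-]C(=O)OC)[C@H]1C[C@@]2(C)[C@H](CC[C@@H](OC(=O)C=C(C)C)[C@@H]2C)[C@@H](OC(=O)/C(C)=C\C)C1=O.CC[NH+](CC)CC | intermediate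
26 | CNP0164025.2, (3R,4R,5R,7R,9R,10S)-9-angeloyloxy-3-senecioyloxy-eremophil-11-en-8-one | C=C(C)[C@H]1C[C@@]2(C)[C@H](CC[C@@H](OC(=O)C=C(C)C)[C@@H]2C)[C@@H](OC(=O)/C(C)=C\C)C1=O | target

**Totals and risks**

Total step count: 17. Longest linear sequence: 17 steps (1 → 26); 13 and 22 enter as purchased acids.

Steps most likely to fail:

1. Step 5 (ring enlargement). What may go wrong: migration of the ring CH2 carbon instead of the quaternary carbon, or displacement of the mesylate by the alkoxide oxygen (epoxide closure). Fallback, setting out from 2 and returning at 11: Wittig ethylidenation of 2 (ethyltriphenylphosphonium bromide, KOtBu, THF) should give the (Z)-ethylidene dithiolane F1. HgCl2/CaCO3 frees the enone, (Z)-ethylidene enone F2. OsO4/NMO should dihydroxylate only the electron-rich exocyclic alkene, from the α-face, to the 1α-hydroxy-1β-[(1S)-1-hydroxyethyl] enone F3. MsCl/Et3N gives the secondary mesylate F4. In F4 the unstrained rotamer (side-chain methyl turned away from the angular methyl) has the mesylate anti to the quaternary carbon, the arrangement of the classical steroid D-homoannulation, so Et3Al should give the ring-enlarged 4α,5β-dimethyl-Δ9(10)-octalin-3,8-dione F5, the C4 epimer of 9. Hydrogenation as in step 7 gives the cis-fused 4α-methyl dione F6 and ketalisation as in step 8 gives its 8-dioxolane F7. NaOMe/MeOH then equilibrates C4, where the ketal-locked cis-decalin should favour the equatorial 4β-methyl, and this returns to 11.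

2. Step 15 (aldol with acetone). What may go wrong: slow or reversible addition to the ketone acceptor, and loss of the tertiary aldol by retro-aldol cleavage or dehydration during work-up. Fallback, setting out from 18 and returning at 21: silylation with TBSOTf/2,6-lutidine gives the 9β-tert-butyldimethylsilyloxy ketone F8. Kinetic deprotonation at the C7 methylene with LDA (1.05 equiv, THF, −78 °C), transmetalation with ZnCl2 and addition of acetone should give the 7β-(2-hydroxypropan-2-yl)-9β-silyloxy ketone F9. HF·pyridine removes the silyl group and returns to 21.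

3. Step 17 (dehydration). What may go wrong: elimination toward the ring methine, which forms the conjugated 7(11)-alkene, or later isomerisation of the isopropenyl ketone into conjugation. Fallback, setting out from 19 and returning at 26: the aldol of step 15 is run with 1-(trimethylsilyl)propan-2-one in place of acetone and quenched cold, to give the β-hydroxysilane, 7β-[2-hydroxy-1-(trimethylsilyl)propan-2-yl]-9β-hydroxy ketone F10 (either C11 configuration). Angeloylation as in step 16 gives its 9β-angelate F11. Acid-induced Peterson elimination (BF3·OEt2, CH2Cl2, −40 °C) can only form the C11=C12 double bond and gives 26.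

**Further compounds**

F1 | step 5 | (7aR,Z)-1-ethylidene-7a-methyl-1,2,3,6,7,7a-hexahydro-5H-inden-5-one 5-(ethane-1,2-diyl dithioketal) | C/C=C1/CCC2=CC3(SCCS3)CC[C@]12C
F2 | step 5 | (7aR,Z)-1-ethylidene-7a-methyl-1,2,3,6,7,7a-hexahydro-5H-inden-5-one | C/C=C1/CCC2=CC(=O)CC[C@]12C
F3 | step 5 | (7aS)-1α-hydroxy-1β-[(1S)-1-hydroxyethyl]-7a-methyl-1,2,3,6,7,7a-hexahydro-5H-inden-5-one | C[C@H](O)[C@@]1(O)CCC2=CC(=O)CC[C@]12C
F4 | step 5 | secondary methanesulfonate of F3 | C[C@H](OS(C)(=O)=O)[C@@]1(O)CCC2=CC(=O)CC[C@]12C
F5 | step 5 | 4α,5β-dimethyl-Δ9(10)-octalin-3,8-dione (C4 epimer of 9) | C1C[C@@]2(C)C(CCC(=O)[C@H]2C)=CC1=O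
F6 | step 5 | cis-fused 4α,5β-dimethyl-10βH-decalin-3,8-dione | C1C[C@@]2(C)[C@H](CCC(=O)[C@H]2C)CC1=O
F7 | step 5 | 4α,5β-dimethyl-10βH-decalin-3,8-dione 8-(1,3-dioxolane) | C1C[C@@]2(C)[C@H](CCC(=O)[C@H]2C)CC13OCCO3
F8 | step 15 | 9β-(tert-butyldimethylsilyloxy)-3α-(3-methylbut-2-enoyloxy)-4β,5β-dimethyl-10βH-decalin-8-one | C1C[C@@]2(C)[C@H](CC[C@@H](OC(=O)C=C(C)C)[C@@H]2C)[C@@H](O[Si](C)(C)C(C)(C)C)C1=O
F9 | step 15 | 9β-(tert-butyldimethylsilyloxy)-11-hydroxy-3α-(3-methylbut-2-enoyloxy)-10βH-eremophilan-8-one | CC(C)(O)[C@H]1C[C@@]2(C)[C@H](CC[C@@H](OC(=O)C=C(C)C)[C@@H]2C)[C@@H](O[Si](C)(C)C(C)(C)C)C1=O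
F10 | step 17 | 9β,11-dihydroxy-12-(trimethylsilyl)-3α-(3-methylbut-2-enoyloxy)-10βH-eremophilan-8-one (C11 epimers) | C[Si](C)(C)CC(C)(O)[C@H]1C[C@@]2(C)[C@H](CC[C@@H](OC(=O)C=C(C)C)[C@@H]2C)[C@@H](O)C1=O
F11 | step 17 | 9β-angeloyloxy-11-hydroxy-12-(trimethylsilyl)-3α-(3-methylbut-2-enoyloxy)-10βH-eremophilan-8-one (C11 epimers) | C[Si](C)(C)CC(C)(O)[C@H]1C[C@@]2(C)[C@H](CC[C@@H](OC(=O)C=C(C)C)[C@@H]2C)[C@@H](OC(=O)/C(C)=C\C)C1=O
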